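The data are simulated from invented constants; scatter was added.

common to all: free catalyst 1.7 mM

| flask | left-handed substrate | right-handed substrate | solid reagent | remark | time |
|---|---|---|---|---|---|
| cedar | 0.050 M | 0.050 M | 0.30 M | run made earlier |  |
| maple | 0.20 M | 0.20 M | 0.30 M | run made earlier |  |
| oak | 0.10 M | 0.10 M | 0.15 M | run made earlier |  |
| flask | 0.10 M | 0.10 M | 0.300 M |  | 10 d |

- cedar (time / d: left-handed product / %, right-handed product / %, left-handed substrate / %): 0.333: 1.2, 4.8, 48.6; 0.833: 5.0, 16.4, 45.3; 1.67: 13.4, 31.7, 35.5; 2.50: 22.4, 42.8, 25.4; 4.00: 38.1, 49.0, 13.5; 5.00: 44.4, 46.4, 7.4; 6.00: 46.0, 49.6, 3.5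
- maple (time / d: left-handed product / %, right-handed product / %, left-handed substrate / %): 0.833: 2.6, 5.5, 48.8; 1.67: 5.1, 11.3, 46.0; 2.50: 4.5, 15.9, 44.3; 3.00: 7.1, 19.6, 42.3; 4.00: 10.7, 26.0, 38.9; 5.00: 13.4, 34.7, 35.8; 6.00: 17.0, 38.8, 31.8
- oak (time / d: left-handed product / %, right-handed product / %, left-handed substrate / %): 1.25: 6.4, 13.4, 44.5; 2.50: 12.4, 29.6, 37.0; 4.00: 20.9, 41.4, 30.1; 5.00: 21.4, 41.2, 28.2; 6.00: 22.4, 44.2, 28.3

(standard deviation of a reading: 1 percentage point)

- free catalyst is single-handed; left-handed substrate and right-handed substrate are mirror images of each other, charged as a racemate, each of them at the stated concentration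
- as a solid, counted per litre of solution: solid reagent
- at the start none of the solid reagent is in solution
- an excess is the difference of the two amounts in percent of their sum
- an excess is below zero if the other one leads

- excess of left-handed product over right-handed product in the product at 25 h
- excess of left-handed product over right-handed product in the product at 10 d
- part of the left-handed substrate and right-handed substrate charged together that has reacted at 10 d

1. The product's excess comes from two rates: the loss of right-handed substrate per amount of it left, and the same for left-handed substrate. Divide one by the other and time drops out.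

2. Call q and r the fractions of their own charges still left, right-handed and left-handed. Maple at 6.00 d gives 3.31 for ln q over ln r, the selectivity factor s. Oak at 2.50 d, on another charge, reads 2.98, and each reading scatters by 1 percentage point.

3. So, as long as s holds, q is r raised to s. My reckoning: at the start, the excess is the difference of the two rates over their sum, −53.6%. If this flask ends at cedar's last reading, r = 0.0700, the excess shrinks to −3.62%, with 96.5% reacted.

4. The forecast gives −50% (−56% to −43%) at 25 h, then −2.5% (−7% to −0.5%) and 97.5% (93% to 99.5%) at 10 d, holding “so reagent is sufficient”.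

5. This flask gives −49.4%, −3.25% and 96.8%, each inside the forecast's range. At 10.0 d, 6.3% of the left-handed charge is left. Through s, that r gives an excess of −3.25%.

    free catalyst + left-handed substrate ⇌ catalyst intermediate A (K = 2.40 /M, k = 3900 /M/h)
    free catalyst + right-handed substrate ⇌ catalyst intermediate B (K = 23.0 /M, k = 270 /M/h)
    partner + catalyst intermediate A → free catalyst + left-handed product (k = 350 /M/h)
    partner + catalyst intermediate B → free catalyst + right-handed product (k = 130 /M/h)
    2 partner → self-condensation product (k = 1.60 /M/h)
    solid reagent ⇌ partner, rate k6*(cs6 - [partner]) while solid is left; crystals form when [partner] > cs6 (solubility = 0.0840 M, k = 0.0240 /h)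

6. With 0.075 M of solid reagent, the neighbour flask stands at r = 82% after 10 d, for which s gives q = 51.8% and an excess of −45.6%. Computed, that flask holds q = 52% and an excess of −45.0%, at 33.1% reacted.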